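**Plan**
The eleven-membered ring is counted from C1, the olefinic CH bonded to the gem-dimethyl carbon. It continues through C2, C3 (carries =CH2), C4, C5, C6, C7 (carries CH3), C8, C9 (acyloxy) and C10 to C11 (CMe2).
Cuts: first the acyl–O bond at C9, then the E C1=C2 bond. C1 is a neopentyl carbon on quaternary C11 and C2 is allylic to the C3 methylidene, so they are the two α-carbons of a twelve-membered allyl neopentyl sulfone. Loss of SO2 from that sulfone gives the carbocycle and the C1=C2–C3=CH2 diene together.
The thiacycle is cut at S–C2 and S–C1. The open chain is cut at C4–C5, C5–C6, C7–CH3, C7–C8 and C10–C11.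
Forward: isobutyronitrile anion (C10–C11) and then a silylacetylide (C7–C8) are added to the two ends of (R)-epichlorohydrin. Carboalumination–hydroxymethylation and the methallyl alcohol dianion carry the chain to C2. Sulfur enters at C1, the twelve-membered ring closes at S–C2, contraction gives the eleven-membered ring, and the ester is made last.
Stereochemistry: C9 is the epichlorohydrin carbon, whose C–O bond is never broken. E C6=C7 comes from syn carboalumination, and E C1=C2 from a trans-fused episulfone.

Key step: step 14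

Remark: the SMILES puts C9 in the (S) configuration. The first nucleophile ends up on C10 and the second on C8, so this maps onto (R)-epichlorohydrin.

**Step 1**
Reactants: 1 isobutyronitrile; 2 (R)-epichlorohydrin
Product: 5 (R)-2,2-dimethyl-3-(oxiran-2-yl)propanenitrile, via lithiated isobutyronitrile 3 (not isolated), via chlorohydrin lithium alkoxide 4 (not isolated)
Conditions: LiN(i-Pr)2, THF, −78 °C; 2 (1.2 equiv), −78 to −30 °C; then rt, 12 h
Reagents that add atoms: none
Why: Epoxide opening by a nitrile-stabilised tertiary carbanion at the free CH2, followed by Williamson-type 3-exo-tet closure of the chlorohydrin alkoxide, moves the oxirane along the chain without touching the C–O bond of the stereocentre, and the quaternary α-carbon excludes the cyclopropanation seen with secondary nitrile anions.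

**Step 2**
Reactants: 5 (R)-2,2-dimethyl-3-(oxiran-2-yl)propanenitrile; 6 trimethylsilylacetylene
Product: 8 (R)-4-hydroxy-2,2-dimethyl-7-(trimethylsilyl)hept-6-ynenitrile, via lithium trimethylsilylacetylide 7 (not isolated)
Conditions: 6, n-BuLi, THF, −78 °C; BF3·OEt2; then 5, −78 °C; aqueous work-up
Reagents that add atoms: none
Why: In the Yamaguchi–Hirao alkynylation the BF3-activated terminal epoxide is opened at its CH2 by a weakly basic acetylide at −78 °C, where the hindered nitrile is inert and C9 keeps its oxygen.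

**Step 3**
Reactants: 8 (R)-4-hydroxy-2,2-dimethyl-7-(trimethylsilyl)hept-6-ynenitrile
Product: 9 (R)-4-[(tert-butyldimethylsilyl)oxy]-2,2-dimethyl-7-(trimethylsilyl)hept-6-ynenitrile
Conditions: TBSCl, imidazole, DMF, rt
Reagents that add atoms: tert-butyldimethylsilyl chloride, CC(C)(C)[Si](C)(C)Cl
Why: Imidazole-promoted silylation of a secondary alcohol blocks cyclisation of the γ-hydroxynitrile and gives a group stable to every base and organometal used later.

**Step 4**
Reactants: 9 (R)-4-[(tert-butyldimethylsilyl)oxy]-2,2-dimethyl-7-(trimethylsilyl)hept-6-ynenitrile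
Product: 11 (R)-4-[(tert-butyldimethylsilyl)oxy]-2,2-dimethyl-7-(trimethylsilyl)hept-6-ynal, via aluminium aldimine 10 (not isolated)
Conditions: i-Bu2AlH, CH2Cl2, −78 °C; then aq potassium sodium tartrate, rt
Reagents that add atoms: water, O
Why: Partial reduction of a nitrile with i-Bu2AlH stops at the N-aluminated aldimine, which hydrolyses to a non-enolisable aldehyde, and the silylated alkyne is not hydroaluminated at this temperature.

**Step 5**
Reactants: 11 (R)-4-[(tert-butyldimethylsilyl)oxy]-2,2-dimethyl-7-(trimethylsilyl)hept-6-ynal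
Product: 13 (S)-4-[(tert-butyldimethylsilyl)oxy]-2,2-dimethylhept-6-yn-1-ol, via silylalkynyl alcohol 12 (not isolated)
Conditions: NaBH4, MeOH, 0 °C; then K2CO3 (0.3 equiv), rt
Reagents that add atoms: none
Why: Borohydride reduction is followed in the same flask by carbonate-catalysed methanolytic protodesilylation of the alkynylsilane, which leaves the secondary silyl ether alone (the descriptor changes only because the priorities change).

**Step 6**
Reactants: 13 (S)-4-[(tert-butyldimethylsilyl)oxy]-2,2-dimethylhept-6-yn-1-ol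
Product: 15 (S)-[(7-bromo-6,6-dimethylhept-1-yn-4-yl)oxy](tert-butyl)dimethylsilane, via neopentyl triflate 14 (not isolated)
Conditions: Tf2O, 2,6-lutidine, CH2Cl2, −78 °C; then n-Bu4NBr, −78 °C to rt
Reagents that add atoms: tetrabutylammonium bromide, CCCC[N+](CCCC)(CCCC)CCCC.[Br-]
Why: In this sulfonylation–SN2 sequence a neopentyl triflate cannot eliminate yet is displaced by soluble bromide at room temperature, and the resulting neopentyl bromide is slow enough in SN2 and in halogen–metal exchange to serve as a latent leaving group through steps 7 to 9.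

**Step 7**
Reactants: 15 (S)-[(7-bromo-6,6-dimethylhept-1-yn-4-yl)oxy](tert-butyl)dimethylsilane
Product: 18 (2E,5S)-8-bromo-5-[(tert-butyldimethylsilyl)oxy]-3,7,7-trimethyloct-2-en-1-ol, via alkenylalane 16 (not isolated), via lithium alanate 17 (not isolated)
Conditions: Me3Al, Cp2ZrCl2 (0.25 equiv), CH2Cl2, 0 °C to rt; excess Me3Al removed in vacuo; n-BuLi, hexane–THF, −78 °C; (CH2O)n, to rt
Reagents that add atoms: trimethylaluminium, C[Al](C)C; formaldehyde (as paraformaldehyde), C=O
Why: Negishi carboalumination adds CH3 and Al syn with Al on the terminal carbon, which fixes E C6=C7, and the derived alanate is hydroxymethylated with retention, a sequence well known for homopropargylic silyl ethers.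

**Step 8**
Reactants: 18 (2E,5S)-8-bromo-5-[(tert-butyldimethylsilyl)oxy]-3,7,7-trimethyloct-2-en-1-ol
Product: 19 (2E,5S)-1,8-dibromo-5-[(tert-butyldimethylsilyl)oxy]-3,7,7-trimethyloct-2-ene
Conditions: CBr4, PPh3, CH2Cl2, −20 to 0 °C
Reagents that add atoms: carbon tetrabromide, BrC(Br)(Br)Br
Why: The Appel reaction converts primary allylic alcohols of the geraniol type to bromides under neutral conditions without allylic shift or loss of alkene geometry.

**Step 9**
Reactants: 19 (2E,5S)-1,8-dibromo-5-[(tert-butyldimethylsilyl)oxy]-3,7,7-trimethyloct-2-ene; 20 2-methylprop-2-en-1-ol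
Product: 22 (5E,8S)-11-bromo-8-[(tert-butyldimethylsilyl)oxy]-6,10,10-trimethyl-2-methylideneundec-5-en-1-ol, via dilithiated methallyl alcohol 21 (not isolated)
Conditions: 20, n-BuLi (2 equiv per 20), TMEDA, Et2O, 0 °C to rt; then 19, THF, −78 to 0 °C
Reagents that add atoms: none
Why: C-alkylation of the cross-conjugated methallyl alcohol dianion forms C4–C5, the 2-substituted allyl nucleophile gives one product from either terminus, and the primary allylic bromide reacts far faster than the neopentyl bromide.

**Step 10**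
Reactants: 22 (5E,8S)-11-bromo-8-[(tert-butyldimethylsilyl)oxy]-6,10,10-trimethyl-2-methylideneundec-5-en-1-ol
Product: 23 S-[(4S,6E)-4-[(tert-butyldimethylsilyl)oxy]-10-(hydroxymethyl)-2,2,6-trimethylundeca-6,10-dien-1-yl] ethanethioate
Conditions: potassium thioacetate, n-Bu4NI (0.1 equiv), DMF, 80 °C
Reagents that add atoms: potassium thioacetate, CC(=O)[S-].[K+]
Why: SN2 displacement of β,β-dimethyl primary bromides by the small, soft thioacetate ion in hot DMF is standard for this hindered class (3-bromo-2,2-dimethylpropan-1-ol is the model), elimination is impossible next to quaternary C11, and the free alcohol, silyl ether and alkenes are inert.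

**Step 11**
Reactants: 23 S-[(4S,6E)-4-[(tert-butyldimethylsilyl)oxy]-10-(hydroxymethyl)-2,2,6-trimethylundeca-6,10-dien-1-yl] ethanethioate
Product: 25 S-[(4S,6E)-4-[(tert-butyldimethylsilyl)oxy]-10-(chloromethyl)-2,2,6-trimethylundeca-6,10-dien-1-yl] ethanethioate, via allylic mesylate 24 (not isolated)
Conditions: MsCl, 2,4,6-collidine, LiCl, DMF, 0 °C
Reagents that add atoms: lithium chloride, [Li+].[Cl-]
Why: In the Collington–Meyers chlorination the allylic mesylate is replaced in situ by chloride under buffered conditions that a thioester tolerates.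

**Step 12**
Reactants: 25 S-[(4S,6E)-4-[(tert-butyldimethylsilyl)oxy]-10-(chloromethyl)-2,2,6-trimethylundeca-6,10-dien-1-yl] ethanethioate
Product: 27 tert-butyl(dimethyl){[(6E,9S)-7,11,11-trimethyl-3-methylidene-1-thiacyclododec-6-en-9-yl]oxy}silane, via chloro thiol 26 (not isolated)
Conditions: syringe-pump addition of 25 to Cs2CO3, degassed DMF–MeOH 9:1, final 1 mM, rt
Reagents that add atoms: none
Why: Methanolysis of the thioester releases a caesium thiolate that closes the twelve-membered ring by intramolecular SN2 (12-exo-tet) at the allylic chloride under high dilution, and an SN2′ pathway would give the identical product.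

**Step 13**
Reactants: 27 tert-butyl(dimethyl){[(6E,9S)-7,11,11-trimethyl-3-methylidene-1-thiacyclododec-6-en-9-yl]oxy}silane
Product: 29 (6E,9S)-9-[(tert-butyldimethylsilyl)oxy]-7,11,11-trimethyl-3-methylidene-1-thiacyclododec-6-ene 1,1-dioxide, via sulfoxide 28 (not isolated)
Conditions: (NH4)6Mo7O24·4H2O (0.1 equiv), 30% aq H2O2, EtOH, 0 °C to rt
Reagents that add atoms: hydrogen peroxide, OO
Why: Molybdate-catalysed peroxide oxidation takes sulfides to sulfones without epoxidising isolated tri- and disubstituted alkenes, as is routine for olefination sulfones.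

**Step 14**
Reactants: 29 (6E,9S)-9-[(tert-butyldimethylsilyl)oxy]-7,11,11-trimethyl-3-methylidene-1-thiacyclododec-6-ene 1,1-dioxide
Product: 32 tert-butyl(dimethyl){[(1S,3E,8E)-3,10,10-trimethyl-7-methylidenecycloundeca-3,8-dien-1-yl]oxy}silane, via C2-bromosulfone 30 (not isolated), via trans-episulfone 31 (not isolated)
Conditions: CBr2F2, KOH/Al2O3, t-BuOH–CH2Cl2, 0 °C to rt
Reagents that add atoms: none
Why: Solid KOH/Al2O3 removes the most acidic proton of 29, the C2–H that is both α to sulfonyl and allylic to the C3 methylidene, and the carbanion takes Br+ from CBr2F2 to give 30; bromination through the methylidene terminus would not matter, because SN2′ closure leads to the same episulfone. A second deprotonation at the only other α site, C1, triggers 1,3-displacement of bromide (3-exo-tet closure of the thiirane ring) to the 1,1-dioxide 31, which expels SO2 cheletropically, so the C1=C2 bond forms and the twelve-membered thiacycle contracts to the eleven-membered carbocycle without any end-to-end C–C closure. This is the one-flask Meyers–Chan form of the Ramberg–Bäcklund reaction, established for macrocyclic sulfones and for allyl sulfones that give 1,3-dienes. No stereocentre is created and remote C9 is untouched; the alkene geometry is decided in 31, whose C2–H is still allylic and acidic, so base should equilibrate it to the less strained trans-fused isomer and stereospecific extrusion should then give the E alkene. The step needs monobromination at C2 rather than C1, which the large acidity gap between an allylic and a neopentyl sulfonyl C–H secures, and it needs the sulfone to have no other exit, which quaternary C11 secures by offering no β-hydrogen. CBr2F2 is chosen over CCl4 because the carbene it leaves, CF2, is sluggish towards the C6=C7 and methylidene bonds, and the silyl ether is stable to solid KOH.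

**Step 15**
Reactants: 32 tert-butyl(dimethyl){[(1S,3E,8E)-3,10,10-trimethyl-7-methylidenecycloundeca-3,8-dien-1-yl]oxy}silane
Product: 33 (1S,3E,8E)-3,10,10-trimethyl-7-methylidenecycloundeca-3,8-dien-1-ol
Conditions: n-Bu4NF, THF, rt
Reagents that add atoms: none
Why: Fluoride desilylation cleaves only the Si–O bond, so C9 keeps its configuration and the triene is not exposed to acid.

**Step 16**
Reactants: 34 isovanillic acid (3-hydroxy-4-methoxybenzoic acid)
Product: 36 3-[(tert-butyldimethylsilyl)oxy]-4-methoxybenzoic acid, via bis-silyl derivative 35 (not isolated)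
Conditions: TBSCl (2.5 equiv), imidazole, DMF, rt; then AcOH–THF–H2O, rt
Reagents that add atoms: tert-butyldimethylsilyl chloride, CC(C)(C)[Si](C)(C)Cl
Why: After exhaustive silylation the far more labile silyl ester is hydrolysed selectively, while the aryl silyl ether resists dilute acid.

**Step 17**
Reactants: 33 (1S,3E,8E)-3,10,10-trimethyl-7-methylidenecycloundeca-3,8-dien-1-ol; 36 3-[(tert-butyldimethylsilyl)oxy]-4-methoxybenzoic acid
Product: 37 (1S,3E,8E)-3,10,10-trimethyl-7-methylidenecycloundeca-3,8-dien-1-yl 3-[(tert-butyldimethylsilyl)oxy]-4-methoxybenzoate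
Conditions: EDC·HCl, DMAP, CH2Cl2, rt
Reagents that add atoms: none
Why: Steglich esterification forms the acyl–O bond and leaves the C9–O bond intact, so the configuration is retained, and the masked phenol cannot self-acylate.

**Step 18**
Reactants: 37 (1S,3E,8E)-3,10,10-trimethyl-7-methylidenecycloundeca-3,8-dien-1-yl 3-[(tert-butyldimethylsilyl)oxy]-4-methoxybenzoate
Product: 38 (1S,3E,8E)-3,10,10-trimethyl-7-methylidenecycloundeca-3,8-dien-1-yl 3-hydroxy-4-methoxybenzoate (target)
Conditions: n-Bu4NF, AcOH, THF, 0 °C
Reagents that add atoms: none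
Why: Aryl silyl ethers are cleaved by buffered fluoride within minutes at 0 °C, conditions under which the benzoate ester and the triene are stable.

**Compound list**
1 | isobutyronitrile | CC(C)C#N | starting material
2 | (R)-epichlorohydrin | ClC[C@H]1CO1 | starting material
3 | lithiated isobutyronitrile (not isolated) | [Li+].C[C-](C)C#N | intermediate
4 | lithium alkoxide of (R)-5-chloro-4-hydroxy-2,2-dimethylpentanenitrile (not isolated) | [Li+].N#CC(C)(C)C[C@@H]([O-])CCl | intermediate
5 | (R)-2,2-dimethyl-3-(oxiran-2-yl)propanenitrile | N#CC(C)(C)C[C@@H]1CO1 | intermediate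
6 | trimethylsilylacetylene | C#C[Si](C)(C)C | starting material
7 | lithium trimethylsilylacetylide (not isolated) | [Li]C#C[Si](C)(C)C | intermediate
8 | (R)-4-hydroxy-2,2-dimethyl-7-(trimethylsilyl)hept-6-ynenitrile | N#CC(C)(C)C[C@@H](O)CC#C[Si](C)(C)C | intermediate
9 | (R)-4-[(tert-butyldimethylsilyl)oxy]-2,2-dimethyl-7-(trimethylsilyl)hept-6-ynenitrile | N#CC(C)(C)C[C@@H](O[Si](C)(C)C(C)(C)C)CC#C[Si](C)(C)C | intermediate
10 | N-(diisobutylaluminio)aldimine of 11 (not isolated) | CC(C)C[Al](CC(C)C)N=CC(C)(C)C[C@@H](O[Si](C)(C)C(C)(C)C)CC#C[Si](C)(C)C | intermediate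
11 | (R)-4-[(tert-butyldimethylsilyl)oxy]-2,2-dimethyl-7-(trimethylsilyl)hept-6-ynal | O=CC(C)(C)C[C@@H](O[Si](C)(C)C(C)(C)C)CC#C[Si](C)(C)C | intermediate
12 | (R)-4-[(tert-butyldimethylsilyl)oxy]-2,2-dimethyl-7-(trimethylsilyl)hept-6-yn-1-ol (not isolated) | OCC(C)(C)C[C@@H](O[Si](C)(C)C(C)(C)C)CC#C[Si](C)(C)C | intermediate
13 | (S)-4-[(tert-butyldimethylsilyl)oxy]-2,2-dimethylhept-6-yn-1-ol | OCC(C)(C)C[C@@H](O[Si](C)(C)C(C)(C)C)CC#C | intermediate
14 | (S)-4-[(tert-butyldimethylsilyl)oxy]-2,2-dimethylhept-6-yn-1-yl trifluoromethanesulfonate (not isolated) | O=S(=O)(OCC(C)(C)C[C@@H](O[Si](C)(C)C(C)(C)C)CC#C)C(F)(F)F | intermediate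
15 | (S)-[(7-bromo-6,6-dimethylhept-1-yn-4-yl)oxy](tert-butyl)dimethylsilane | BrCC(C)(C)C[C@@H](O[Si](C)(C)C(C)(C)C)CC#C | intermediate
16 | (E)-alkenyl(dimethyl)alane from syn Me–Al addition to 15, Al on C6, C9 (S) (not isolated) | BrCC(C)(C)C[C@@H](O[Si](C)(C)C(C)(C)C)C/C(C)=C/[Al](C)C | intermediate
17 | lithium n-butyl(dimethyl)alkenylalanate from 16 (not isolated) | [Li+].BrCC(C)(C)C[C@@H](O[Si](C)(C)C(C)(C)C)C/C(C)=C/[Al-](C)(C)CCCC | intermediate
18 | (2E,5S)-8-bromo-5-[(tert-butyldimethylsilyl)oxy]-3,7,7-trimethyloct-2-en-1-ol | BrCC(C)(C)C[C@@H](O[Si](C)(C)C(C)(C)C)C/C(C)=C/CO | intermediate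
19 | (2E,5S)-1,8-dibromo-5-[(tert-butyldimethylsilyl)oxy]-3,7,7-trimethyloct-2-ene | BrCC(C)(C)C[C@@H](O[Si](C)(C)C(C)(C)C)C/C(C)=C/CBr | intermediate
20 | 2-methylprop-2-en-1-ol | C=C(C)CO | starting material
21 | dilithiated 2-methylprop-2-en-1-ol (not isolated) | [Li]CC(=C)CO[Li] | intermediate
22 | (5E,8S)-11-bromo-8-[(tert-butyldimethylsilyl)oxy]-6,10,10-trimethyl-2-methylideneundec-5-en-1-ol | BrCC(C)(C)C[C@@H](O[Si](C)(C)C(C)(C)C)C/C(C)=C/CCC(=C)CO | intermediate
23 | S-[(4S,6E)-4-[(tert-butyldimethylsilyl)oxy]-10-(hydroxymethyl)-2,2,6-trimethylundeca-6,10-dien-1-yl] ethanethioate | CC(=O)SCC(C)(C)C[C@@H](O[Si](C)(C)C(C)(C)C)C/C(C)=C/CCC(=C)CO | intermediate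
24 | allylic methanesulfonate of 23 (not isolated) | CC(=O)SCC(C)(C)C[C@@H](O[Si](C)(C)C(C)(C)C)C/C(C)=C/CCC(=C)COS(C)(=O)=O | intermediate
25 | S-[(4S,6E)-4-[(tert-butyldimethylsilyl)oxy]-10-(chloromethyl)-2,2,6-trimethylundeca-6,10-dien-1-yl] ethanethioate | CC(=O)SCC(C)(C)C[C@@H](O[Si](C)(C)C(C)(C)C)C/C(C)=C/CCC(=C)CCl | intermediate
26 | (4S,6E)-4-[(tert-butyldimethylsilyl)oxy]-10-(chloromethyl)-2,2,6-trimethylundeca-6,10-diene-1-thiol, present as caesium thiolate (not isolated) | SCC(C)(C)C[C@@H](O[Si](C)(C)C(C)(C)C)C/C(C)=C/CCC(=C)CCl | intermediate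
27 | tert-butyl(dimethyl){[(6E,9S)-7,11,11-trimethyl-3-methylidene-1-thiacyclododec-6-en-9-yl]oxy}silane | C=C1CSCC(C)(C)C[C@@H](O[Si](C)(C)C(C)(C)C)C/C(C)=C/CC1 | intermediate
28 | 1-oxide of 27, either configuration at sulfur (not isolated) | C=C1CS(=O)CC(C)(C)C[C@@H](O[Si](C)(C)C(C)(C)C)C/C(C)=C/CC1 | intermediate
29 | (6E,9S)-9-[(tert-butyldimethylsilyl)oxy]-7,11,11-trimethyl-3-methylidene-1-thiacyclododec-6-ene 1,1-dioxide | C=C1CS(=O)(=O)CC(C)(C)C[C@@H](O[Si](C)(C)C(C)(C)C)C/C(C)=C/CC1 | intermediate
30 | 2-bromo derivative of 29, bromine on allylic C2, either epimer (not isolated) | C=C1C(Br)S(=O)(=O)CC(C)(C)C[C@@H](O[Si](C)(C)C(C)(C)C)C/C(C)=C/CC1 | intermediate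
31 | trans-fused episulfone across C1 and C2 (12-thiabicyclo[9.1.0]dodecene 12,12-dioxide), drawn as one of the two trans-fused forms (not isolated) | C=C1[C@H]2[C@H](C(C)(C)C[C@@H](O[Si](C)(C)C(C)(C)C)C/C(C)=C/CC1)S2(=O)=O | intermediate
32 | tert-butyl(dimethyl){[(1S,3E,8E)-3,10,10-trimethyl-7-methylidenecycloundeca-3,8-dien-1-yl]oxy}silane | C=C1/C=C/C(C)(C)C[C@@H](O[Si](C)(C)C(C)(C)C)C/C(C)=C/CC1 | intermediate
33 | (1S,3E,8E)-3,10,10-trimethyl-7-methylidenecycloundeca-3,8-dien-1-ol | C=C1/C=C/C(C)(C)C[C@@H](O)C/C(C)=C/CC1 | intermediate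
34 | isovanillic acid | COc1ccc(C(=O)O)cc1O | starting material
35 | tert-butyldimethylsilyl 3-[(tert-butyldimethylsilyl)oxy]-4-methoxybenzoate (not isolated) | COc1ccc(C(=O)O[Si](C)(C)C(C)(C)C)cc1O[Si](C)(C)C(C)(C)C | intermediate
36 | 3-[(tert-butyldimethylsilyl)oxy]-4-methoxybenzoic acid | COc1ccc(C(=O)O)cc1O[Si](C)(C)C(C)(C)C | intermediate
37 | (1S,3E,8E)-3,10,10-trimethyl-7-methylidenecycloundeca-3,8-dien-1-yl 3-[(tert-butyldimethylsilyl)oxy]-4-methoxybenzoate | C=C1/C=C/C(C)(C)C[C@@H](OC(=O)c2ccc(OC)c(O[Si](C)(C)C(C)(C)C)c2)C/C(C)=C/CC1 | intermediate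
38 | (1S,3E,8E)-3,10,10-trimethyl-7-methylidenecycloundeca-3,8-dien-1-yl 3-hydroxy-4-methoxybenzoate | C=C1/C=C/C(C)(C)C[C@@H](OC(=O)c2ccc(OC)c(O)c2)C/C(C)=C/CC1 | target

**Step count**
Total steps: 18. Longest linear sequence: 17 (steps 1 to 15, then 17 and 18). Step 16 is a one-step side branch.

**Steps most likely to fail**

Risk 1, step 14.
- What may go wrong: repeated bromination at acidic C2 may outrun the slower deprotonation at hindered C1.
- The delocalised allyl sulfonyl anion may let the C3 methylidene migrate into the ring.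
- E selectivity may be incomplete.
- Fallback: halogenation and elimination are separated, so that neither takes place under equilibrating base.
- Setting out from sulfone 29, one equivalent of n-BuLi in THF at −78 °C gives the C2-lithiated sulfone F1.
- Quenching with C2Cl6 gives the isolated C2-chlorosulfone F2.
- KOt-Bu in THF (−78 to 0 °C) then runs the classical two-stage Ramberg–Bäcklund reaction through 31 and rejoins the route at 32.

Risk 2, step 12.
- What may go wrong: intermolecular S-alkylation (oligomerisation) and methanolysis of the allylic chloride may compete with the irreversible closure of the twelve-membered ring.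
- Fallback: an irreversible C–S closure is replaced by a reversible S–S closure followed by sulfur extrusion.
- Setting out from 25, potassium thioacetate in DMF at rt gives the bis(thioacetate) F3.
- K2CO3 in degassed MeOH frees the dithiol F4.
- I2 and Et3N in CH2Cl2–MeOH at high dilution give the thirteen-membered cyclic disulfide F5. Thiolate-catalysed exchange allows oligomers to revert to this monomer.
- P(NEt2)3 in toluene attacks the less hindered allylic sulfur. The tethered neopentyl thiolate then displaces the thiophosphonium group at C2, and direct and allylic attack give the same product.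
- The phosphine sulfide is lost and the route is rejoined at 27.

Risk 3, step 1.
- What may go wrong: direct displacement of chloride by the nitrile anion would erode the enantiomeric purity of the only stereocentre.
- A second addition to the newly formed epoxide may occur.
- The alkoxide may add to the nitrile.
- Fallback: the two nucleophiles are introduced in the opposite order on the other enantiomer.
- Setting out from 6 (as its acetylide 7), purchased (S)-epichlorohydrin F6 and BF3·OEt2 at −78 °C give (S)-1-chloro-5-(trimethylsilyl)pent-4-yn-2-ol F7. The C–Cl bond is not attacked under these conditions.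
- Powdered NaOH in Et2O closes it to (S)-trimethyl[3-(oxiran-2-yl)prop-1-yn-1-yl]silane F8.
- Lithiated nitrile 3 opens F8 at its CH2 in THF (−78 °C to rt), and the route is rejoined at 8.

**Further compounds**
F1 | step 14 | C2-lithiated sulfone from 29 | C=C1C([Li])S(=O)(=O)CC(C)(C)C[C@@H](O[Si](C)(C)C(C)(C)C)C/C(C)=C/CC1
F2 | step 14 | 2-chloro derivative of 29, chlorine on allylic C2, either epimer | C=C1C(Cl)S(=O)(=O)CC(C)(C)C[C@@H](O[Si](C)(C)C(C)(C)C)C/C(C)=C/CC1
F3 | step 12 | bis(thioacetate) of the C1,C2-dithiol, (4S,6E) | CC(=O)SCC(C)(C)C[C@@H](O[Si](C)(C)C(C)(C)C)C/C(C)=C/CCC(=C)CSC(C)=O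
F4 | step 12 | (4S,6E)-4-[(tert-butyldimethylsilyl)oxy]-2,2,6-trimethyl-10-(sulfanylmethyl)undeca-6,10-diene-1-thiol | SCC(C)(C)C[C@@H](O[Si](C)(C)C(C)(C)C)C/C(C)=C/CCC(=C)CS
F5 | step 12 | (7E,10S)-10-[(tert-butyldimethylsilyl)oxy]-8,12,12-trimethyl-4-methylidene-1,2-dithiacyclotridec-7-ene | C=C1CSSCC(C)(C)C[C@@H](O[Si](C)(C)C(C)(C)C)C/C(C)=C/CC1
F6 | step 1 | (S)-epichlorohydrin (purchased) | ClC[C@@H]1CO1
F7 | step 1 | (S)-1-chloro-5-(trimethylsilyl)pent-4-yn-2-ol | ClC[C@@H](O)CC#C[Si](C)(C)C
F8 | step 1 | (S)-trimethyl[3-(oxiran-2-yl)prop-1-yn-1-yl]silane | C[Si](C)(C)C#CC[C@H]1CO1
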